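**Retrosynthetic overview**

1. The last step is acid hydrolysis of two aryl MOM ethers and one dioxolane on ring B. Before it, the diaryl ketone is made from a silyl-protected diaryl carbinol by desilylation and oxidation.
2. Key disconnection: ring A carries in sequence C5–OH, C6–(carbinol carbon) and C1–OMe, then C2–H, C3–Me and C4–Br. This phenol/carbon/alkoxy triad is what a vinylketene–alkoxyalkyne benzannulation delivers, so ring A is cut at C5–C6, C1–C2 and C4–C5 into a (2-bromovinyl)ketene (C2–C5, from a diazo ketone by Wolff rearrangement) and a methoxyalkyne (C1, C6) that already bears ring B on its propargylic carbon.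
3. The methoxyalkyne comes from lithium methoxyacetylide and a fully substituted ring-B benzaldehyde. That aldehyde comes from 3,5-dihydroxybenzonitrile, whose nitrile keeps the future ketone carbon distinct from the formyl carbon: MOM protection, 2,6-dibromination, two Br/Mg exchanges (prenyl, then formyl), acetalisation, DIBAL-H reduction.
4. The diazo ketone comes from (E)-3-bromo-2-methylacrylic acid (methylmalonate + bromoform) via Weinreb amide, methyl ketone and detrifluoroacetylative diazo transfer.
5. Ring order: ring B is bought as the arene and only decorated; ring A is the only ring built, in step 14, through a transient cyclobutenone.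

Key step: step 14

Remark: pestalone B has no stereocentre, so no absolute configuration has to be set; the only stereocentre on the route (the carbinol carbon of 14, 15, 29 and 30) is carried as a racemate and is removed by the oxidation in step 16.

**Route**

Step 1
Reactants: 1 3,5-dihydroxybenzonitrile
Product: 2 3,5-bis(methoxymethoxy)benzonitrile
Conditions: MOMCl (2.5 equiv), i-Pr2NEt (3 equiv), CH2Cl2, 0 °C → rt
Reagents that add atoms: chloromethyl methyl ether (MOMCl), COCCl
Why: O-alkylation of both phenols with the α-chloro ether under amine base (Williamson-type MOM ether formation) should give the acid-labile bis-ether that survives all organometallic steps.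

Step 2
Reactants: 2 3,5-bis(methoxymethoxy)benzonitrile
Product: 3 2,6-dibromo-3,5-bis(methoxymethoxy)benzonitrile
Conditions: NBS (2.2 equiv), MeCN, 0 → 40 °C
Reagents that add atoms: N-bromosuccinimide, O=C1CCC(=O)N1Br
Why: Electrophilic aromatic bromination should go twice to the equivalent positions that are ortho to one ether and para to the other (C2, C6), because the site between the two ethers is the most hindered, as is usual for 5-substituted resorcinol diethers.

Step 3
Reactants: 3 2,6-dibromo-3,5-bis(methoxymethoxy)benzonitrile; 4 prenyl bromide (1-bromo-3-methylbut-2-ene)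
Product: 6 2-bromo-3,5-bis(methoxymethoxy)-6-(3-methylbut-2-en-1-yl)benzonitrile, via arylmagnesium chloride 5 (not isolated)
Conditions: i-PrMgCl·LiCl (1.05 equiv), THF, −20 °C; Li2CuCl4 (5 mol %), then 4, −20 → 0 °C
Reagents that add atoms: none
Why: Bromine–magnesium exchange with the turbo-Grignard reagent is fast at a bromide flanked by nitrile and alkoxy groups and tolerates the nitrile, the second bromide of the resulting anion exchanges slowly, and copper-catalysed allylic substitution by the aryl nucleophile should occur at the primary carbon of prenyl bromide (SN2) because the tertiary γ-carbon is closed to a doubly ortho-substituted aryl group.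

Step 4
Reactants: 6 2-bromo-3,5-bis(methoxymethoxy)-6-(3-methylbut-2-en-1-yl)benzonitrile
Product: 8 2-formyl-3,5-bis(methoxymethoxy)-6-(3-methylbut-2-en-1-yl)benzonitrile, via arylmagnesium chloride 7 (not isolated)
Conditions: i-PrMgCl·LiCl (1.1 equiv), THF, −10 → 0 °C; DMF (3 equiv), −20 °C → rt; aq. NH4Cl
Reagents that add atoms: N,N-dimethylformamide, CN(C)C=O
Why: A second bromine–magnesium exchange ortho to the nitrile followed by formylation of the arylmagnesium with DMF (Bouveault aldehyde synthesis) should place the formyl carbon at C2, the tetrahedral aminoalkoxide preventing over-addition until work-up.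

Step 5
Reactants: 8 2-formyl-3,5-bis(methoxymethoxy)-6-(3-methylbut-2-en-1-yl)benzonitrile
Product: 9 2-(1,3-dioxolan-2-yl)-3,5-bis(methoxymethoxy)-6-(3-methylbut-2-en-1-yl)benzonitrile
Conditions: (TMSOCH2)2 (1.5 equiv), TMSOTf (5 mol %), CH2Cl2, −78 → −20 °C; pyridine quench
Reagents that add atoms: 1,2-bis(trimethylsilyloxy)ethane, C[Si](C)(C)OCCO[Si](C)(C)C
Why: Silyl-triflate-catalysed acetalisation with the bis-silyl ether of ethylene glycol converts the electron-rich aldehyde into its dioxolane at low temperature, driven by formation of hexamethyldisiloxane and mild enough to leave the aryl MOM ethers untouched.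

Step 6
Reactants: 9 2-(1,3-dioxolan-2-yl)-3,5-bis(methoxymethoxy)-6-(3-methylbut-2-en-1-yl)benzonitrile
Product: 11 2-(1,3-dioxolan-2-yl)-3,5-bis(methoxymethoxy)-6-(3-methylbut-2-en-1-yl)benzaldehyde, via aluminium aldimine 10 (not isolated)
Conditions: DIBAL-H (1.3 equiv), toluene, −78 → −40 °C; MeOH; aq. Rochelle salt, then NaOAc/AcOH buffer (pH 5), 0 °C
Reagents that add atoms: water, O
Why: DIBAL-H delivers one hydride to the nitrile to give an N-aluminio aldimine that is not reduced further at low temperature (partial reduction of a nitrile), and buffered hydrolysis should release the aldehyde while dioxolane and MOM ethers remain.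

Step 7
Reactants: 11 2-(1,3-dioxolan-2-yl)-3,5-bis(methoxymethoxy)-6-(3-methylbut-2-en-1-yl)benzaldehyde; 12 chloroacetaldehyde dimethyl acetal (2-chloro-1,1-dimethoxyethane)
Product: 14 rac-1-[2-(1,3-dioxolan-2-yl)-3,5-bis(methoxymethoxy)-6-(3-methylbut-2-en-1-yl)phenyl]-3-methoxyprop-2-yn-1-ol, via lithium methoxyacetylide 13 (not isolated)
Conditions: 12 (1.5 equiv), LiNEt2 (from Et2NH/n-BuLi, 4.5 equiv), THF, 0 °C; then 11, −78 → −40 °C; aq. NaHCO3; Et3N-deactivated SiO2
Reagents that add atoms: none
Why: Lithium diethylamide converts the chloroacetal by two eliminations and a deprotonation into lithium methoxyacetylide, whose 1,2-addition to the non-enolisable aldehyde (acetylide addition) sets the carbinol centre without control, so 14 is racemic and the centre is later oxidised away.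

Step 8
Reactants: 14 rac-1-[2-(1,3-dioxolan-2-yl)-3,5-bis(methoxymethoxy)-6-(3-methylbut-2-en-1-yl)phenyl]-3-methoxyprop-2-yn-1-ol
Product: 15 rac-tert-butyl({1-[2-(1,3-dioxolan-2-yl)-3,5-bis(methoxymethoxy)-6-(3-methylbut-2-en-1-yl)phenyl]-3-methoxyprop-2-yn-1-yl}oxy)dimethylsilane
Conditions: TBSCl (1.5 equiv), imidazole (3 equiv), DMAP (cat.), DMF, rt
Reagents that add atoms: tert-butyldimethylsilyl chloride, CC(C)(C)[Si](C)(C)Cl
Why: Base-mediated silyl ether formation masks the hydroxyl that would otherwise acylate the ketene, and it avoids the acid that would trigger Meyer–Schuster rearrangement of the γ-hydroxy ynol ether.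

Step 9
Reactants: 16 diethyl methylmalonate; 17 bromoform
Product: 18 diethyl 2-(dibromomethyl)-2-methylmalonate
Conditions: NaH (1.1 equiv), THF, 0 °C → rt; 17 (1.5 equiv), 65 °C
Reagents that add atoms: none
Why: The malonate enolate is C-alkylated by bromoform through capture of dibromocarbene and protonation (formal substitution), which places the CHBr2 group on the quaternary carbon.

Step 10
Reactants: 18 diethyl 2-(dibromomethyl)-2-methylmalonate
Product: 19 (E)-3-bromo-2-methylprop-2-enoic acid
Conditions: KOH (5 equiv), EtOH/H2O, reflux; then aq. HCl to pH 1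
Reagents that add atoms: potassium hydroxide, [K+].[OH-]
Why: Saponification of both esters followed by decarboxylative elimination of bromide (Grob-type fragmentation of the β-bromo carboxylate) should give the bromoacrylic acid as the favoured E isomer with bromine trans to the carboxyl group.

Step 11
Reactants: 19 (E)-3-bromo-2-methylprop-2-enoic acid
Product: 21 (E)-3-bromo-N-methoxy-N,2-dimethylprop-2-enamide, via acid chloride 20 (not isolated)
Conditions: (COCl)2 (1.2 equiv), DMF (cat.), CH2Cl2, 0 °C → rt; then MeNH(OMe)·HCl (1.3 equiv), Et3N (3 equiv), CH2Cl2, 0 °C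
Reagents that add atoms: N,O-dimethylhydroxylamine hydrochloride, CNOC.Cl
Why: Acid chloride formation and N-acylation of the hydroxylamine (Weinreb amide synthesis) proceed without touching the vinyl bromide or its geometry.

Step 12
Reactants: 21 (E)-3-bromo-N-methoxy-N,2-dimethylprop-2-enamide
Product: 22 (E)-4-bromo-3-methylbut-3-en-2-one
Conditions: MeMgBr (1.3 equiv), THF, 0 °C; aq. NH4Cl
Reagents that add atoms: methylmagnesium bromide, C[Mg]Br
Why: Grignard addition stops at the chelated tetrahedral intermediate, which collapses to the methyl ketone only on work-up (Weinreb ketone synthesis), and the amide is too poor an acceptor for conjugate addition–elimination at the bromoalkene.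

Step 13
Reactants: 22 (E)-4-bromo-3-methylbut-3-en-2-one
Product: 24 (E)-4-bromo-1-diazo-3-methylbut-3-en-2-one, via trifluoroacetyl diketone 23 (not isolated)
Conditions: LiHMDS (1.1 equiv), THF, −78 °C; CF3CO2CH2CF3 (1.2 equiv); aq. HCl work-up; then MsN3 (1.5 equiv), Et3N (1.5 equiv), H2O (1 equiv), MeCN, rt
Reagents that add atoms: methanesulfonyl azide, CS(=O)(=O)N=[N+]=[N-]
Why: Kinetic enolisation at the methyl group and Claisen-type trifluoroacetylation activate the ketone for Regitz diazo transfer, after which the trifluoroacetyl group is lost to the sulfonamide (detrifluoroacetylative diazo transfer), a route that avoids diazomethane and its dipolar cycloaddition to the enone.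

Step 14
Reactants: 24 (E)-4-bromo-1-diazo-3-methylbut-3-en-2-one; 15 rac-tert-butyl({1-[2-(1,3-dioxolan-2-yl)-3,5-bis(methoxymethoxy)-6-(3-methylbut-2-en-1-yl)phenyl]-3-methoxyprop-2-yn-1-yl}oxy)dimethylsilane
Product: 29 rac-2-bromo-6-{[tert-butyl(dimethyl)silyl]oxy[2-(1,3-dioxolan-2-yl)-3,5-bis(methoxymethoxy)-6-(3-methylbut-2-en-1-yl)phenyl]methyl}-5-methoxy-3-methylphenol, via vinylketene 25 (not isolated), via vinylcyclobutenone 26 (not isolated), via dienylketene 27 (not isolated), via cyclohexadienone 28 (not isolated)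
Conditions: 24 (2 equiv, slow addition), hν (365 nm), degassed ClCH2CH2Cl, rt; then 80 °C
Reagents that add atoms: none
Why: Irradiation expels N2 from 24 and the bromoalkenyl group migrates (photochemical Wolff rearrangement) to give vinylketene 25, which undergoes a regioselective [2+2] cycloaddition with ynol ether 15 in which the nucleophilic β-carbon of the alkyne (future C6) bonds to the ketene carbonyl carbon (future C5) and the methoxy-bearing carbon (future C1) to the ketene α-carbon (future C2), giving vinylcyclobutenone 26. A 4π-electrocyclic opening of 26 breaks the C2–C5 bond to give dienylketene 27, whose disrotatory 6π-electrocyclisation forms C4–C5 and closes the six-membered ring A as dienone 28, and enolisation then gives phenol 29. This is the Danheiser benzannulation in its α-diazo ketone variant with an alkoxyalkyne, which is the closest known reaction type. No lasting stereocentre is created, since the sp3 centres of 26 and 28 disappear on ring opening and on tautomerisation and the racemic carbinol carbon of 15 is not touched. The step needs regioselectivity in the [2+2] event, which the polarisation of the ynol ether secures so that OH, the carbinol carbon and OMe end up on C5, C6 and C1, and it needs chemoselectivity for the alkyne over the prenyl alkene, which the far higher reactivity of the electron-rich ynol ether toward ketenes secures. The E geometry of the bromoalkene is retained in the migration and keeps bromine on the outside of the closing triene terminus, and irradiation at 365 nm should leave the C–Br bonds alone.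

Step 15
Reactants: 29 rac-2-bromo-6-{[tert-butyl(dimethyl)silyl]oxy[2-(1,3-dioxolan-2-yl)-3,5-bis(methoxymethoxy)-6-(3-methylbut-2-en-1-yl)phenyl]methyl}-5-methoxy-3-methylphenol
Product: 30 rac-2-bromo-6-{[2-(1,3-dioxolan-2-yl)-3,5-bis(methoxymethoxy)-6-(3-methylbut-2-en-1-yl)phenyl](hydroxy)methyl}-5-methoxy-3-methylphenol
Conditions: TBAF (1.2 equiv), THF, 0 °C; aq. NH4Cl
Reagents that add atoms: none
Why: Fluoride-mediated silyl ether cleavage frees the benzylic carbinol without acid, which keeps the ionisable o-hydroxybenzhydrol, the dioxolane and the MOM ethers intact.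

Step 16
Reactants: 30 rac-2-bromo-6-{[2-(1,3-dioxolan-2-yl)-3,5-bis(methoxymethoxy)-6-(3-methylbut-2-en-1-yl)phenyl](hydroxy)methyl}-5-methoxy-3-methylphenol
Product: 31 (3-bromo-2-hydroxy-6-methoxy-4-methylphenyl)[2-(1,3-dioxolan-2-yl)-3,5-bis(methoxymethoxy)-6-(3-methylbut-2-en-1-yl)phenyl]methanone
Conditions: Dess–Martin periodinane (1.3 equiv), NaHCO3, CH2Cl2, 0 °C → rt
Reagents that add atoms: none
Why: Dess–Martin oxidation converts the hindered diaryl carbinol into the ketone under buffered conditions, the phenol has both ortho positions blocked so that ring oxidation is not expected, and the new carbonyl is stabilised by a hydrogen bond to that phenol.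

Step 17
Reactants: 31 (3-bromo-2-hydroxy-6-methoxy-4-methylphenyl)[2-(1,3-dioxolan-2-yl)-3,5-bis(methoxymethoxy)-6-(3-methylbut-2-en-1-yl)phenyl]methanone
Product: 32 pestalone B, 2-(3-bromo-2-hydroxy-6-methoxy-4-methylbenzoyl)-4,6-dihydroxy-3-(3-methylbut-2-en-1-yl)benzaldehyde
Conditions: 3 M aq. HCl/THF (1:3), 40 °C
Reagents that add atoms: water, O
Why: Dilute aqueous acid hydrolyses the electron-rich aryl dioxolane and both aryl MOM ethers (acetal hydrolysis) under conditions that ortho-prenyl phenols commonly tolerate, since closure to a chroman needs stronger acid.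

**Compound list**

1 | 3,5-dihydroxybenzonitrile | N#Cc1cc(O)cc(O)c1 | starting material
2 | 3,5-bis(methoxymethoxy)benzonitrile | N#Cc1cc(OCOC)cc(OCOC)c1 | intermediate
3 | 2,6-dibromo-3,5-bis(methoxymethoxy)benzonitrile | N#Cc1c(Br)c(OCOC)cc(OCOC)c1Br | intermediate
4 | prenyl bromide (1-bromo-3-methylbut-2-ene) | CC(C)=CCBr | starting material
5 | [3-bromo-2-cyano-4,6-bis(methoxymethoxy)phenyl]magnesium chloride | N#Cc1c(Br)c(OCOC)cc(OCOC)c1[Mg]Cl | intermediate
6 | 2-bromo-3,5-bis(methoxymethoxy)-6-(3-methylbut-2-en-1-yl)benzonitrile | N#Cc1c(Br)c(OCOC)cc(OCOC)c1CC=C(C)C | intermediate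
7 | [2-cyano-4,6-bis(methoxymethoxy)-3-(3-methylbut-2-en-1-yl)phenyl]magnesium chloride | N#Cc1c([Mg]Cl)c(OCOC)cc(OCOC)c1CC=C(C)C | intermediate
8 | 2-formyl-3,5-bis(methoxymethoxy)-6-(3-methylbut-2-en-1-yl)benzonitrile | N#Cc1c(C=O)c(OCOC)cc(OCOC)c1CC=C(C)C | intermediate
9 | 2-(1,3-dioxolan-2-yl)-3,5-bis(methoxymethoxy)-6-(3-methylbut-2-en-1-yl)benzonitrile | N#Cc1c(C2OCCO2)c(OCOC)cc(OCOC)c1CC=C(C)C | intermediate
10 | N-(diisobutylalumanyl) aldimine of aldehyde 11 | CC(C)C[Al](CC(C)C)N=Cc1c(C2OCCO2)c(OCOC)cc(OCOC)c1CC=C(C)C | intermediate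
11 | 2-(1,3-dioxolan-2-yl)-3,5-bis(methoxymethoxy)-6-(3-methylbut-2-en-1-yl)benzaldehyde | O=Cc1c(C2OCCO2)c(OCOC)cc(OCOC)c1CC=C(C)C | intermediate
12 | chloroacetaldehyde dimethyl acetal (2-chloro-1,1-dimethoxyethane) | COC(CCl)OC | starting material
13 | lithium methoxyacetylide | [Li+].[C-]#COC | intermediate
14 | rac-1-[2-(1,3-dioxolan-2-yl)-3,5-bis(methoxymethoxy)-6-(3-methylbut-2-en-1-yl)phenyl]-3-methoxyprop-2-yn-1-ol | COC#CC(O)c1c(C2OCCO2)c(OCOC)cc(OCOC)c1CC=C(C)C | intermediate
15 | rac-tert-butyl({1-[2-(1,3-dioxolan-2-yl)-3,5-bis(methoxymethoxy)-6-(3-methylbut-2-en-1-yl)phenyl]-3-methoxyprop-2-yn-1-yl}oxy)dimethylsilane | COC#CC(O[Si](C)(C)C(C)(C)C)c1c(C2OCCO2)c(OCOC)cc(OCOC)c1CC=C(C)C | intermediate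
16 | diethyl methylmalonate | CCOC(=O)C(C)C(=O)OCC | starting material
17 | bromoform | BrC(Br)Br | starting material
18 | diethyl 2-(dibromomethyl)-2-methylmalonate | CCOC(=O)C(C)(C(Br)Br)C(=O)OCC | intermediate
19 | (E)-3-bromo-2-methylprop-2-enoic acid | C/C(=C\Br)C(=O)O | intermediate
20 | (E)-3-bromo-2-methylprop-2-enoyl chloride | C/C(=C\Br)C(=O)Cl | intermediate
21 | (E)-3-bromo-N-methoxy-N,2-dimethylprop-2-enamide | C/C(=C\Br)C(=O)N(C)OC | intermediate
22 | (E)-4-bromo-3-methylbut-3-en-2-one | C/C(=C\Br)C(C)=O | intermediate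
23 | (E)-6-bromo-1,1,1-trifluoro-5-methylhex-5-ene-2,4-dione | C/C(=C\Br)C(=O)CC(=O)C(F)(F)F | intermediate
24 | (E)-4-bromo-1-diazo-3-methylbut-3-en-2-one | C/C(=C\Br)C(=O)C=[N+]=[N-] | intermediate
25 | (E)-4-bromo-3-methylbuta-1,3-dien-1-one, the (2-bromovinyl)ketene | C/C(=C\Br)C=C=O | intermediate
26 | 4-[(E)-1-bromoprop-1-en-2-yl]-3-methoxy-2-{[tert-butyl(dimethyl)silyl]oxy[2-(1,3-dioxolan-2-yl)-3,5-bis(methoxymethoxy)-6-(3-methylbut-2-en-1-yl)phenyl]methyl}cyclobut-2-en-1-one (mixture of diastereomers) | COC1=C(C(O[Si](C)(C)C(C)(C)C)c2c(C3OCCO3)c(OCOC)cc(OCOC)c2CC=C(C)C)C(=O)C1/C(C)=C/Br | intermediate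
27 | (3E,5E)-6-bromo-3-methoxy-5-methyl-2-{[tert-butyl(dimethyl)silyl]oxy[2-(1,3-dioxolan-2-yl)-3,5-bis(methoxymethoxy)-6-(3-methylbut-2-en-1-yl)phenyl]methyl}hexa-1,3,5-trien-1-one (racemic) | O=C=C(C(O[Si](C)(C)C(C)(C)C)c1c(C2OCCO2)c(OCOC)cc(OCOC)c1CC=C(C)C)\C(OC)=C/C(C)=C/Br | intermediate
28 | 6-bromo-3-methoxy-5-methyl-2-{[tert-butyl(dimethyl)silyl]oxy[2-(1,3-dioxolan-2-yl)-3,5-bis(methoxymethoxy)-6-(3-methylbut-2-en-1-yl)phenyl]methyl}cyclohexa-2,4-dien-1-one (mixture of diastereomers) | O=C1C(Br)C(C)=CC(OC)=C1C(O[Si](C)(C)C(C)(C)C)c1c(C2OCCO2)c(OCOC)cc(OCOC)c1CC=C(C)C | intermediate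
29 | rac-2-bromo-6-{[tert-butyl(dimethyl)silyl]oxy[2-(1,3-dioxolan-2-yl)-3,5-bis(methoxymethoxy)-6-(3-methylbut-2-en-1-yl)phenyl]methyl}-5-methoxy-3-methylphenol | COc1cc(C)c(Br)c(O)c1C(O[Si](C)(C)C(C)(C)C)c1c(C2OCCO2)c(OCOC)cc(OCOC)c1CC=C(C)C | intermediate
30 | rac-2-bromo-6-{[2-(1,3-dioxolan-2-yl)-3,5-bis(methoxymethoxy)-6-(3-methylbut-2-en-1-yl)phenyl](hydroxy)methyl}-5-methoxy-3-methylphenol | COc1cc(C)c(Br)c(O)c1C(O)c1c(C2OCCO2)c(OCOC)cc(OCOC)c1CC=C(C)C | intermediate
31 | (3-bromo-2-hydroxy-6-methoxy-4-methylphenyl)[2-(1,3-dioxolan-2-yl)-3,5-bis(methoxymethoxy)-6-(3-methylbut-2-en-1-yl)phenyl]methanone | COc1cc(C)c(Br)c(O)c1C(=O)c1c(C2OCCO2)c(OCOC)cc(OCOC)c1CC=C(C)C | intermediate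
32 | pestalone B, 2-(3-bromo-2-hydroxy-6-methoxy-4-methylbenzoyl)-4,6-dihydroxy-3-(3-methylbut-2-en-1-yl)benzaldehyde | COc1cc(C)c(Br)c(O)c1C(=O)c1c(C=O)c(O)cc(O)c1CC=C(C)C | target

**Step count and risk**

Total step count: 17. Longest linear sequence: 12 steps (steps 1–8, then 14–17); the diazo ketone branch (steps 9–13) has 5 steps.

The three steps most likely to fail:

Step 14 (benzannulation). Capture of ketene 25 by the β-branched, doubly ortho-shielded ynol ether 15 may be too slow, so that ketene dimerisation and O-acylation of the product phenol consume the diazo ketone; the 6π closure next to the bulky carbinol substituent may also stall at the cyclobutenone stage. The fallback leaves the benzannulation and joins a preformed ring A to the ring-B aldehyde 11, coming back to the route at target 32. Commercial 3-methoxy-5-methylphenol would be brominated at both positions ortho to the hydroxyl (NBS, cat. i-Pr2NH, CH2Cl2) to give 2,6-dibromo-3-methoxy-5-methylphenol F1, which would be protected (MOMCl, i-Pr2NEt) as 1,3-dibromo-4-methoxy-2-(methoxymethoxy)-6-methylbenzene F2. Bromine–lithium exchange (n-BuLi, THF, −78 °C) should take place at the bromide flanked by two oxygen substituents and give [3-bromo-6-methoxy-2-(methoxymethoxy)-4-methylphenyl]lithium F3, which would add to aldehyde 11 to give rac-[3-bromo-6-methoxy-2-(methoxymethoxy)-4-methylphenyl][2-(1,3-dioxolan-2-yl)-3,5-bis(methoxymethoxy)-6-(3-methylbut-2-en-1-yl)phenyl]methanol F4. Dess–Martin oxidation would give [3-bromo-6-methoxy-2-(methoxymethoxy)-4-methylphenyl][2-(1,3-dioxolan-2-yl)-3,5-bis(methoxymethoxy)-6-(3-methylbut-2-en-1-yl)phenyl]methanone F5, and aqueous HCl in THF would then remove the three MOM groups and the dioxolane to reach 32.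

Step 17 (global deprotection). Under protic acid the phenol freed next to the prenyl group may add to the alkene (chroman formation) before the last MOM ether is cleaved, and the o-formyl benzophenone may isomerise on prolonged exposure. The fallback sets out from ketone 31, returns at 32, and separates the two unmaskings while avoiding protic acid for the MOM ethers. Transacetalisation (PPTS, acetone/H2O, rt) would give 2-(3-bromo-2-hydroxy-6-methoxy-4-methylbenzoyl)-4,6-bis(methoxymethoxy)-3-(3-methylbut-2-en-1-yl)benzaldehyde F7. Treatment with TMSOTf and 2,2′-bipyridyl in CH2Cl2 at 0 °C would then exchange the aryl MOM ethers for silyl ethers, giving 2-{3-bromo-6-methoxy-4-methyl-2-[(trimethylsilyl)oxy]benzoyl}-3-(3-methylbut-2-en-1-yl)-4,6-bis[(trimethylsilyl)oxy]benzaldehyde F8, which neutral aqueous work-up would hydrolyse to 32.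

Step 16 (oxidation). Ionisation of the o-hydroxybenzhydrol to an o-quinone methide, or oxidation at the free, electron-rich phenol, may compete with oxidation of the very hindered carbinol. The fallback sets out from phenol 29, returns at 32, and changes the order of protection. The phenol would first be capped (NaH, MOMCl, THF, 0 °C) to give rac-tert-butyl{[3-bromo-6-methoxy-2-(methoxymethoxy)-4-methylphenyl][2-(1,3-dioxolan-2-yl)-3,5-bis(methoxymethoxy)-6-(3-methylbut-2-en-1-yl)phenyl]methoxy}dimethylsilane F6. TBAF would then give carbinol F4, Dess–Martin oxidation would give ketone F5, and aqueous HCl in THF would give 32, as in the fallback for step 14.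

**Further compounds**

F1 | step 14 | 2,6-dibromo-3-methoxy-5-methylphenol | COc1cc(C)c(Br)c(O)c1Br
F2 | step 14 | 1,3-dibromo-4-methoxy-2-(methoxymethoxy)-6-methylbenzene | COCOc1c(Br)c(C)cc(OC)c1Br
F3 | step 14 | [3-bromo-6-methoxy-2-(methoxymethoxy)-4-methylphenyl]lithium | [Li]c1c(OC)cc(C)c(Br)c1OCOC
F4 | step 14 | rac-[3-bromo-6-methoxy-2-(methoxymethoxy)-4-methylphenyl][2-(1,3-dioxolan-2-yl)-3,5-bis(methoxymethoxy)-6-(3-methylbut-2-en-1-yl)phenyl]methanol | COCOc1c(Br)c(C)cc(OC)c1C(O)c1c(C2OCCO2)c(OCOC)cc(OCOC)c1CC=C(C)C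
F5 | step 14 | [3-bromo-6-methoxy-2-(methoxymethoxy)-4-methylphenyl][2-(1,3-dioxolan-2-yl)-3,5-bis(methoxymethoxy)-6-(3-methylbut-2-en-1-yl)phenyl]methanone | COCOc1c(Br)c(C)cc(OC)c1C(=O)c1c(C2OCCO2)c(OCOC)cc(OCOC)c1CC=C(C)C
F6 | step 16 | rac-tert-butyl{[3-bromo-6-methoxy-2-(methoxymethoxy)-4-methylphenyl][2-(1,3-dioxolan-2-yl)-3,5-bis(methoxymethoxy)-6-(3-methylbut-2-en-1-yl)phenyl]methoxy}dimethylsilane | COCOc1c(Br)c(C)cc(OC)c1C(O[Si](C)(C)C(C)(C)C)c1c(C2OCCO2)c(OCOC)cc(OCOC)c1CC=C(C)C
F7 | step 17 | 2-(3-bromo-2-hydroxy-6-methoxy-4-methylbenzoyl)-4,6-bis(methoxymethoxy)-3-(3-methylbut-2-en-1-yl)benzaldehyde | COc1cc(C)c(Br)c(O)c1C(=O)c1c(C=O)c(OCOC)cc(OCOC)c1CC=C(C)C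
F8 | step 17 | 2-{3-bromo-6-methoxy-4-methyl-2-[(trimethylsilyl)oxy]benzoyl}-3-(3-methylbut-2-en-1-yl)-4,6-bis[(trimethylsilyl)oxy]benzaldehyde | COc1cc(C)c(Br)c(O[Si](C)(C)C)c1C(=O)c1c(C=O)c(O[Si](C)(C)C)cc(O[Si](C)(C)C)c1CC=C(C)C
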